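The target in this flask comes from an intermediate, and the reagent that starts the chain also consumes the target.

    starting material + reagent → intermediate + by-product (k1 = 0.0021 L mol⁻¹ s⁻¹)
    intermediate → target (k2 = 0.0038 s⁻¹)
    starting material + intermediate → side product (k3 = 2.7 × 10⁻⁴ L mol⁻¹ s⁻¹)
    reagent + target → over-reaction product (k4 = 0.0025 L mol⁻¹ s⁻¹)

starting material 0.25 M; reagent 0.125 M; time 4.0 d

- percent here means starting material units held: one side product counts as two
- the reaction counts as stopped when no species that holds the starting material changes by six tenths of a point or more over the second half of the time
- run time (flask): 4.0 d

1. why nothing more happens at 4.0 d, or that something still does (the reagent has run out first / forward and back rates have come level / all of the starting material has reacted / it is still moving)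
2. part of the starting material gone at 4.0 d
3. the target standing at 4.0 d, as a percentage of the starting material charged
4. the over-reaction product standing at 4.0 d, as a percentage of the starting material charged

**In the flask.** The reagent is charged at half the concentration of the starting material, which makes it the limiting reagent. Its half-life by the first step, at the charged c(starting material), is 22.0 min, far shorter than the run of 4.0 d. An intermediate molecule has a half-life of 3.04 min on its way to target, and hardly any turns to side product at the charged c(starting material).

**The fork.** Each reagent molecule meets either starting material or target. Its odds for target are s times c(target)/c(starting material), where s, the selectivity factor, is the rate constant of attack on target divided by that of attack on starting material, 1.19.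

**Expected state.** Call the conversion x. By this hand reckoning, the odds grow roughly in step with conversion, averaging s times 0.5 x, so the over-reacted part is that average times x. Reagent pays once per converted unit and again per over-reacted unit, and these two together equal c(reagent)/c(starting material) as charged. This gives x = 40.3%, over-reaction product 9.68% and target 30.6%.

**Not to touch.** The reagent charge stays as weighed: in this reckoning x stands below the ratio c(reagent)/c(starting material) and moves with it.

**Forecast.** The forecast says the reagent has run out first: “it is gone within hours”. It gives conversion 41%, target 30.3% and over-reaction product 9.6%. The hand reckoning lies slightly lower in conversion and slightly higher in target and over-reaction product.

**Result.** In the flask, the reagent has run out first, with 0% of its charge standing at 4.00 d. Conversion in this flask is 40.8%, target 29.9% and over-reaction product 9.76%. With the simulated conversion, s gives this flask 9.90% over-reaction product. For the neighbour flask charged with 0.075 M of reagent, s gives conversion 26.0% and over-reaction product 4.02%. That neighbour flask stands at 26.5% and 3.87%.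

(Its constants were set for the occasion; the run is a simulation.)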